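Sunday's feed brings reagent at 0.125 d⁻¹, counted in charges of starting material, and I wanted to know whether that keeps up with the starting material.

| flask | starting material | reagent | remark | time |
|---|---|---|---|---|
| eta | 0.011 M | 0.0165 M | run made earlier |  |
| beta | 0.0074 M | 0.0165 M | run made earlier |  |
| delta | 0.017 M | 0.0165 M | run made earlier |  |
| epsilon | 0.011 M | 0.025 M | run made earlier |  |
| Wednesday's | 0.011 M | 0.0165 M | everything together at the start | 20 d |
| Monday's | 0.011 M (fed, over 12 d) | 0.0165 M | all else is in the flask from the start; the feed brings no volume worth counting | 20 d |
| Sunday's | 0.011 M | 0.0165 M (fed, over 12 d) | all else is in the flask from the start; the feed brings no volume worth counting | 20 d |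
| Thursday's | 0.011 M | 0.0165 M (fed, over 3.0 d) | all else is in the flask from the start; the feed brings no volume worth counting | 20 d |

* the flask with the highest amount of target, in percent of the starting material charged ("all alike" if they lie within 1.5 percentage points) (Wednesday's / Monday's / Sunday's / Thursday's / all alike)
* final target, as a percentage of the starting material charged, in Wednesday's
* final target, as a percentage of the starting material charged, in Monday's
* final target, as a percentage of the starting material charged, in Sunday's
* final target, as a percentage of the starting material charged, in Thursday's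

- percentages count the starting material that a species holds: one side product counts as two
- the numbers in the tables scatter by 1 percentage point (one standard deviation)
- candidate steps: starting material <-> intermediate + leaving ligand; reagent + intermediate -> target; reagent -> decomposition product; starting material + intermediate -> side product

| run | time / d | target / % |
|---|---|---|
| eta | 1.67 | 33.5 |
| eta | 2.50 | 46.8 |
| eta | 4.00 | 58.2 |
| eta | 6.00 | 75.5 |
| eta | 8.00 | 82.0 |
| eta | 12.0 | 90.2 |
| eta | 20.0 | 95.6 |
| beta | 3.00 | 52.1 |
| beta | 6.00 | 75.6 |
| beta | 8.00 | 84.7 |
| beta | 12.0 | 92.0 |
| beta | 15.0 | 97.4 |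
| beta | 20.0 | 97.7 |
| delta | 1.04 | 22.1 |
| delta | 3.00 | 51.0 |
| delta | 6.00 | 70.0 |
| delta | 8.00 | 74.5 |
| delta | 12.0 | 83.5 |
| delta | 15.0 | 87.8 |
| delta | 20.0 | 91.8 |
| epsilon | 1.67 | 33.9 |
| epsilon | 3.00 | 52.2 |
| epsilon | 6.00 | 75.9 |
| epsilon | 10.0 | 88.9 |
| epsilon | 20.0 | 98.4 |

(readings scatter by 1 percentage point)

I read the tables across at 6.00 d. Eta gave 75.5%, beta, at 0.0074 M of starting material, 75.6%, and epsilon, at 0.025 M of reagent, 75.9%. With a scatter of 1 percentage point these are one reading, so the fraction turned did not follow either charge. I therefore took the step from starting material to intermediate and leaving ligand as rate-limiting, with reagent catching the intermediate behind it. Eta's reading gives a clock of 0.234 d⁻¹, a little under the forecast's 0.25. Delta, at 0.017 M, already lay lower with 70.0%, so I kept the clock to the first 3.0 d.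

By 3.0 d the clock has opened 0.505 of the charge. Sunday's has by then delivered 0.375 of a charge of reagent. That gives a cover of 0.743, reagent delivered over starting material opened, both as fractions of the charge. It stands below one, so I expected Sunday's to lose target. Thursday's has delivered its 1.50 charges by then, a cover of 2.97. Wednesday's repeats eta, which read 95.6% at 20.0 d. In Monday's the last parcels get 8.00 d, and eta read 82.0% at that age.

The forecast named Wednesday's: 96.5% for Wednesday's, 92% for Monday's, 93% for Sunday's (86% to 96%) and 96% for Thursday's, saying “starved reagent slows capture and invites side product”.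

The flasks gave 97.4% in Wednesday's, 92.2% in Monday's, 88.2% in Sunday's and 95.7% in Thursday's.

    starting material ⇌ intermediate + leaving ligand (K = 4.20 × 10⁻⁵ M, k = 3.00 × 10⁻⁶ s⁻¹)
    reagent + intermediate → target (k = 0.240 L mol⁻¹ s⁻¹)
    reagent → decomposition product (k = 5.20 × 10⁻⁹ s⁻¹)
    starting material + intermediate → side product (k = 0.00130 L mol⁻¹ s⁻¹)

Sunday's, with cover 0.743, ended with side product 8.52%, and Thursday's, with cover 2.97, ended with 2.15%. The neighbour is Wednesday's with 0.0041 M of reagent. Its cover at 3.0 d is 0.738. Its reagent charge is 0.373 of the starting material charge, which makes reagent the limiting reagent and caps target at 37.3%. That flask gave target 37.3%, with reagent down to 0% of its own charge, side product 13.3% and starting material 49% still there.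

The runs stem from a simulated flask for an exercise; noise was put on by code.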